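**Plan**

- Retrosynthesis: ring A is opened at O2–C3 (alkynol on an ynenone), the C3–C4 unit with the side chain is cut off at C4–C4a (enol triflate + dienyne), chlorine is removed from C5, ring B is opened at C5–C6 (methyl ketone + ester), and the chain is cut at C8–C8a (aldehyde + diketone enol silane) and C7–C8 (lactate enolate + alkoxymethyl halide).
- Enabling feature: C8a bears the C9 acetyl group and C4a of ring B, two acyl carbons. It is therefore carried as a carbon with two identical acetyl groups, and the one that becomes C4a–C5 is chosen only when ring B closes.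
- Forward: C6–C7–C8 aldehyde ester from (S)-lactic acid, aldol union with a 3-substituted pentane-2,4-dione (C8–C8a), O2/O8 acetonide, Claisen closure of ring B, C5 chlorination, O4a triflate, Sonogashira coupling, deprotection, ring A last by 6-endo closure of O2 on C3.
- Stereochemistry: C7 from (S)-lactic acid (enolate alkylation with retention through its pivalaldehyde acetal); C8 from C7 (chelation-controlled aldol); C8a from C8 (the dioxane chair selects one acetyl); C5′ from (S)-2-methylbutan-1-ol; both side-chain alkenes from E-selective olefinations.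

Key step: step 12

Remark: target numbering (1H-isochromene: C1, O2, C3, C4, C4a, C5–C8, C8a; acetyl carbonyl C9; side chain C1′–C7′) is used for all intermediates; in the benzo[d][1,3]dioxine names, positions 4, 4a, 5, 6, 7, 8, 8a are C1, C8a, C4a, C5, C6, C7, C8; compound 9 (the silyl enol ether of pentane-2,4-dione), benzyl chloromethyl ether, the formyl ylide and the silylpropargyl phosphonate are taken as purchased.

**Route**

Step 1
Reactants: 1 (S)-lactic acid
Product: 2 (2S,5S)-2-tert-butyl-5-methyl-1,3-dioxolan-4-one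
Conditions: pivalaldehyde, TsOH·H2O (cat.), H2SO4 (cat.), pentane, reflux (Dean–Stark); crystallization from pentane/Et2O, −78 °C
Reagents that add atoms: pivalaldehyde, CC(C)(C)C=O
Why: Acid-catalysed acetalization gives mainly the cis dioxolanone, which is purified by crystallization and stores the lactate configuration in the acetal centre.

Step 2
Reactants: 2
Product: 4 (2S,5R)-5-[(benzyloxy)methyl]-2-tert-butyl-5-methyl-1,3-dioxolan-4-one, via dioxolanone lithium enolate 3 (not isolated)
Conditions: LiN(iPr)2, THF, −78 °C; BnOCH2Cl, −78 → −30 °C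
Reagents that add atoms: benzyl chloromethyl ether, ClCOCc1ccccc1
Why: Enolate alkylation with self-regeneration of the stereocentre: the electrophile enters anti to tert-butyl, so the C7–C8 bond replaces hydrogen with retention and fixes C7.

Step 3
Reactants: 4
Product: 5 methyl (2R)-3-(benzyloxy)-2-hydroxy-2-methylpropanoate
Conditions: NaOMe (0.2 equiv), MeOH, 0 °C → rt
Reagents that add atoms: methanol, CO
Why: Transesterification opens the lactone acetal and the hemiacetal loses pivalaldehyde; C7 is quaternary and cannot epimerize.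

Step 4
Reactants: 5
Product: 6 methyl (2R)-3-(benzyloxy)-2-[(tert-butyldimethylsilyl)oxy]-2-methylpropanoate
Conditions: tBuMe2SiOTf, 2,6-lutidine, CH2Cl2, 0 °C → rt
Reagents that add atoms: tert-butyldimethylsilyl trifluoromethanesulfonate, CC(C)(C)[Si](C)(C)OS(=O)(=O)C(F)(F)F
Why: Silyl triflate with a hindered pyridine base silylates the tertiary α-hydroxy ester; the ether is not a chelating donor in the aldol step and should survive until the acidic fluoride deprotection.

Step 5
Reactants: 6
Product: 7 methyl (2R)-2-[(tert-butyldimethylsilyl)oxy]-3-hydroxy-2-methylpropanoate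
Conditions: H2 (1 atm), Pd/C (10%), EtOAc, rt
Reagents that add atoms: none
Why: Neutral hydrogenolysis of the benzyl ether leaves ester and silyl ether untouched and cannot move the silyl group to the primary oxygen.

Step 6
Reactants: 7
Product: 8 methyl (2R)-2-[(tert-butyldimethylsilyl)oxy]-2-methyl-3-oxopropanoate
Conditions: Dess–Martin periodinane, CH2Cl2, rt
Reagents that add atoms: none
Why: Dess–Martin oxidation of the primary alcohol gives the C8 aldehyde, which has no α-hydrogen and can neither enolize nor epimerize.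

Step 7
Reactants: 9 (Z)-4-[(trimethylsilyl)oxy]pent-3-en-2-one
Product: 10 3-[(benzyloxy)methyl]pentane-2,4-dione
Conditions: BnOCH2Cl, ZnBr2 (5 mol %), CH2Cl2, 0 °C → rt
Reagents that add atoms: benzyl chloromethyl ether, ClCOCc1ccccc1
Why: Lewis-acid-catalysed alkylation of a silyl enol ether by an α-chloro ether (oxocarbenium ion) puts C1 on carbon, where a basic enolate alkylation would favour oxygen.

Step 8
Reactants: 10
Product: 11 3-[(benzyloxy)methyl]-4-[(trimethylsilyl)oxy]pent-3-en-2-one
Conditions: Me3SiCl, Et3N, MeCN, rt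
Reagents that add atoms: chlorotrimethylsilane, C[Si](C)(C)Cl
Why: Soft enolization and O-silylation of the 2-substituted 1,3-diketone; the alkene geometry is of no consequence because C8a carries two identical acetyl groups after the aldol step.

Step 9
Reactants: 8 methyl (2R)-2-[(tert-butyldimethylsilyl)oxy]-2-methyl-3-oxopropanoate; 11 3-[(benzyloxy)methyl]-4-[(trimethylsilyl)oxy]pent-3-en-2-one
Product: 13 methyl (2R,3R)-4-acetyl-4-[(benzyloxy)methyl]-2-[(tert-butyldimethylsilyl)oxy]-3-hydroxy-2-methyl-5-oxohexanoate, via titanium aldolate 12 (not isolated)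
Conditions: 8, TiCl4 (1.1 equiv), CH2Cl2, −78 °C; then 11, −78 °C; H2O
Reagents that add atoms: none
Why: Mukaiyama aldol addition under chelation control: TiCl4 bridges the aldehyde oxygen and the ester carbonyl, the enol silane attacks anti to the C7–O bond and past the C7 methyl group (polar Felkin–Anh within the chelate), so C8 should form as R with O8 anti to O7 along the C6–C8a chain, which becomes the cis 7,8-diol of ring B; C8a has no hydrogen, so the adduct cannot dehydrate.

Step 10
Reactants: 13
Product: 14 methyl (2R,3R)-4-acetyl-2-[(tert-butyldimethylsilyl)oxy]-3-hydroxy-4-(hydroxymethyl)-2-methyl-5-oxohexanoate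
Conditions: H2 (1 atm), Pd/C (10%), EtOAc, rt
Reagents that add atoms: none
Why: Neutral hydrogenolysis frees the C1 hydroxyl without touching ketones, ester or silyl ether and without the base that would trigger retro-aldol cleavage.

Step 11
Reactants: 14
Product: 15 methyl (2R)-2-[(tert-butyldimethylsilyl)oxy]-2-[(4R)-5,5-diacetyl-2,2-dimethyl-1,3-dioxan-4-yl]propanoate
Conditions: Me2C(OMe)2, pyridinium p-toluenesulfonate (cat.), CH2Cl2, rt
Reagents that add atoms: 2,2-dimethoxypropane, COC(C)(C)OC
Why: Acid-catalysed transacetalization forms the six-membered O2/O8 acetonide, which blocks retro-aldol cleavage at C8–C8a and fixes the chair that tells the two acetyl groups apart.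

Step 12
Reactants: 15
Product: 18 (4aR,8R,8aR)-4a-acetyl-8-[(tert-butyldimethylsilyl)oxy]-2,2,8-trimethylhexahydro-4H-benzo[d][1,3]dioxine-5,7-dione (ring B 1,3-dione), via acetyl potassium enolate 16 (not isolated), via dione potassium enolate 17 (not isolated)
Conditions: KN(SiMe3)2 (2.5 equiv), THF (0.01 M), −78 → 0 °C; AcOH
Reagents that add atoms: none
Why: KN(SiMe3)2 can enolize only the two acetyl groups (C7 and C8a are quaternary); the methyl ketone enolate adds to the C6 ester carbonyl and expels methoxide (intramolecular Claisen or Dieckmann-type acylation of a ketone enolate by an ester, the classical entry to cyclohexane-1,3-diones), and the dione is deprotonated at C5 as it forms, which makes the closure irreversible and shields it from methoxide. Ring B closes by 6-exo-trig attack of C5 on C6 (6-(enolexo) mode). The only new stereocentre, C8a, is controlled by C8 through the acetonide: the 2,2-dimethyl-1,3-dioxane is locked in the chair with the C7 branch equatorial on C8, so one acetyl on C8a is axial and the other equatorial. Closure through the equatorial acetyl passes through a trans-fused chair–chair transition state in which only the C7 silyloxy group and the spectator acetyl are syn-axial, whereas closure through the axial acetyl needs a cis-fused bicycle with the C7 methyl syn-axial to the spectator acetyl and O8 axial on the new ring. The step thus needs selection between two diastereotopic acetyl groups and C- over O-acylation; the first is secured by the dioxane chair, the second by the stability of the diketonate (an enol lactone from O-acylation would be reopened by methoxide). The spectator acetyl ends axial, anti to H8 and cis to O8, which is the C8a configuration of the target.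

Step 13
Reactants: 18
Product: 19 (4aS,8R,8aR)-4a-acetyl-8-[(tert-butyldimethylsilyl)oxy]-6-chloro-5-hydroxy-2,2,8-trimethyl-4a,8a-dihydro-4H-benzo[d][1,3]dioxin-7(8H)-one (enol form of the C5-chloro dione)
Conditions: N-chlorosuccinimide (1.0 equiv), CH2Cl2, 0 °C
Reagents that add atoms: N-chlorosuccinimide, O=C1CCC(=O)N1Cl
Why: Electrophilic chlorination of the enol of a cyclic 1,3-dione at its central carbon: C5 is the only doubly activated position, one equivalent should stop at the monochloride, and the C9 methyl ketone is not enolized under these neutral conditions.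

Step 14
Reactants: 19
Product: 21 (4aS,8R,8aR)-4a-acetyl-8-[(tert-butyldimethylsilyl)oxy]-6-chloro-2,2,8-trimethyl-7-oxo-4a,7,8,8a-tetrahydro-4H-benzo[d][1,3]dioxin-5-yl trifluoromethanesulfonate, via dione sodium enolate 20 (not isolated)
Conditions: NaH, THF, 0 °C; N-(5-chloropyridin-2-yl)bis(trifluoromethanesulfonyl)imide, 0 °C → rt
Reagents that add atoms: N-(5-chloropyridin-2-yl)bis(trifluoromethanesulfonyl)imide, FC(F)(F)S(=O)(=O)N(c1ccc(Cl)cn1)S(=O)(=O)C(F)(F)F
Why: O-Sulfonylation of the 1,3-dione enolate to the β-triflyloxy enone: O6 lies between the C7 methyl group and the axial tert-butyldimethylsilyl ether, whereas O4a is flanked only by the tied-back C1 methylene, and the sodium ion chelated between O4a and the C9 carbonyl oxygen can deliver the bulky triflimide, so the triflate is expected mainly on O4a.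

Step 15
Reactants: 22 (S)-2-methylbutan-1-ol
Product: 23 (S)-2-methylbutanal
Conditions: TEMPO (10 mol %), PhI(OAc)2 (1.1 equiv), CH2Cl2, rt; used at once as a solution
Reagents that add atoms: none
Why: Nitroxyl-catalysed oxidation under neutral, non-enolizing conditions gives the α-branched aldehyde without loss of configuration.

Step 16
Reactants: 23
Product: 24 (2E,4S)-2,4-dimethylhex-2-enal
Conditions: Ph3P=C(CH3)CHO, toluene, 80 °C
Reagents that add atoms: 2-(triphenylphosphoranylidene)propanal, CC(C=O)=P(c1ccccc1)(c1ccccc1)c1ccccc1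
Why: Wittig olefination with a stabilized formyl ylide gives the E-trisubstituted enal; no base is present, so the stereocentre next to the aldehyde is not epimerized before it becomes allylic.

Step 17
Reactants: 24
Product: 25 trimethyl[(3E,5E,7S)-5,7-dimethylnona-3,5-dien-1-yn-1-yl]silane
Conditions: (EtO)2P(O)CH2C≡CSiMe3, LiN(SiMe3)2, THF, −78 °C → rt
Reagents that add atoms: diethyl [3-(trimethylsilyl)prop-2-yn-1-yl]phosphonate, CCOP(=O)(OCC)CC#C[Si](C)(C)C
Why: Horner–Wadsworth–Emmons olefination with the lithiated propargyl phosphonate gives the E-disubstituted alkene conjugated to the protected alkyne.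

Step 18
Reactants: 25
Product: 26 (3E,5E,7S)-5,7-dimethylnona-3,5-dien-1-yne
Conditions: K2CO3 (0.2 equiv), MeOH, rt
Reagents that add atoms: none
Why: Carbonate-catalysed methanolysis of the alkynylsilane (protodesilylation) frees the terminal alkyne.

Step 19
Reactants: 21 the C4a enol triflate; 26 (3E,5E,7S)-5,7-dimethylnona-3,5-dien-1-yne
Product: 27 (4aS,8R,8aR)-4a-acetyl-8-[(tert-butyldimethylsilyl)oxy]-6-chloro-5-[(3E,5E,7S)-5,7-dimethylnona-3,5-dien-1-yn-1-yl]-2,2,8-trimethyl-4a,8a-dihydro-4H-benzo[d][1,3]dioxin-7(8H)-one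
Conditions: Pd(PPh3)2Cl2 (5 mol %), CuI (10 mol %), Et3N, THF, rt
Reagents that add atoms: none
Why: Sonogashira coupling: the β-triflyloxy enone adds oxidatively to zerovalent palladium at C4a–O far faster than the C5 vinyl chloride, the C9 ketone is a spectator, and the copper acetylide of 26 delivers C4–C3 with the whole side chain.

Step 20
Reactants: 27
Product: 28 (4S,5R,6R)-4-acetyl-2-chloro-3-[(3E,5E,7S)-5,7-dimethylnona-3,5-dien-1-yn-1-yl]-5,6-dihydroxy-4-(hydroxymethyl)-6-methylcyclohex-2-en-1-one
Conditions: 48% aq. HF, MeCN, 0 °C → rt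
Reagents that add atoms: none
Why: Acidic fluoride cleaves the tertiary silyl ether at silicon and hydrolyses the dioxane acetal in one operation; the medium is never basic, so the β-hydroxy ketone arrays at C8a cannot undergo retro-aldol cleavage, and any material that already closes ring A here is the target.

Step 21
Reactants: 28
Product: 29 (7R,8R,8aS)-8a-acetyl-5-chloro-3-[(1E,3E,5S)-3,5-dimethylhepta-1,3-dien-1-yl]-7,8-dihydroxy-7-methyl-8,8a-dihydro-1H-isochromen-6(7H)-one (CNP0307047.1)
Conditions: Ph3PAuNTf2 (5 mol %), CH2Cl2, rt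
Reagents that add atoms: none
Why: Gold-catalysed 6-endo-dig hydroalkoxylation (cycloisomerization of an alkynol): the C1 hydroxyl adds to C3, the alkyne carbon that is the δ-terminus of the ynenone and bears the cation-stabilizing dienyl group, and protodeauration at C4 gives the 1H-isochromene; O8 cannot reach C3 without a bridgehead alkene and 5-exo attack at C4 is electronically mismatched.

**Compound list**

1 | (S)-lactic acid | C[C@H](O)C(=O)O | starting material
2 | (2S,5S)-2-tert-butyl-5-methyl-1,3-dioxolan-4-one | C[C@@H]1O[C@H](C(C)(C)C)OC1=O | intermediate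
3 | lithium enolate of 2 (lithium (2S)-2-tert-butyl-5-methyl-1,3-dioxol-4-olate) | CC1=C(O[Li])O[C@@H](C(C)(C)C)O1 | intermediate
4 | (2S,5R)-5-[(benzyloxy)methyl]-2-tert-butyl-5-methyl-1,3-dioxolan-4-one | C[C@]1(COCc2ccccc2)O[C@H](C(C)(C)C)OC1=O | intermediate
5 | methyl (2R)-3-(benzyloxy)-2-hydroxy-2-methylpropanoate | COC(=O)[C@](C)(O)COCc1ccccc1 | intermediate
6 | methyl (2R)-3-(benzyloxy)-2-[(tert-butyldimethylsilyl)oxy]-2-methylpropanoate | COC(=O)[C@](C)(O[Si](C)(C)C(C)(C)C)COCc1ccccc1 | intermediate
7 | methyl (2R)-2-[(tert-butyldimethylsilyl)oxy]-3-hydroxy-2-methylpropanoate | COC(=O)[C@](C)(O[Si](C)(C)C(C)(C)C)CO | intermediate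
8 | methyl (2R)-2-[(tert-butyldimethylsilyl)oxy]-2-methyl-3-oxopropanoate | COC(=O)[C@](C)(O[Si](C)(C)C(C)(C)C)C=O | intermediate
9 | (Z)-4-[(trimethylsilyl)oxy]pent-3-en-2-one | CC(=O)/C=C(/C)O[Si](C)(C)C | starting material
10 | 3-[(benzyloxy)methyl]pentane-2,4-dione | CC(=O)C(COCc1ccccc1)C(C)=O | intermediate
11 | 3-[(benzyloxy)methyl]-4-[(trimethylsilyl)oxy]pent-3-en-2-one (E/Z mixture, either serves) | CC(=O)C(COCc1ccccc1)=C(C)O[Si](C)(C)C | intermediate
12 | trichlorotitanium C8 alkoxide of 13 | COC(=O)[C@](C)(O[Si](C)(C)C(C)(C)C)[C@H](O[Ti](Cl)(Cl)Cl)C(COCc1ccccc1)(C(C)=O)C(C)=O | intermediate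
13 | methyl (2R,3R)-4-acetyl-4-[(benzyloxy)methyl]-2-[(tert-butyldimethylsilyl)oxy]-3-hydroxy-2-methyl-5-oxohexanoate | COC(=O)[C@](C)(O[Si](C)(C)C(C)(C)C)[C@H](O)C(COCc1ccccc1)(C(C)=O)C(C)=O | intermediate
14 | methyl (2R,3R)-4-acetyl-2-[(tert-butyldimethylsilyl)oxy]-3-hydroxy-4-(hydroxymethyl)-2-methyl-5-oxohexanoate | COC(=O)[C@](C)(O[Si](C)(C)C(C)(C)C)[C@H](O)C(CO)(C(C)=O)C(C)=O | intermediate
15 | methyl (2R)-2-[(tert-butyldimethylsilyl)oxy]-2-[(4R)-5,5-diacetyl-2,2-dimethyl-1,3-dioxan-4-yl]propanoate | COC(=O)[C@](C)(O[Si](C)(C)C(C)(C)C)[C@@H]1OC(C)(C)OCC1(C(C)=O)C(C)=O | intermediate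
16 | potassium enolate of the equatorial acetyl group of 15 | COC(=O)[C@](C)(O[Si](C)(C)C(C)(C)C)[C@@H]1OC(C)(C)OC[C@@]1(C(C)=O)C(=C)O[K] | intermediate
17 | potassium enolate of dione 18 | [K]OC1=CC(=O)[C@](C)(O[Si](C)(C)C(C)(C)C)[C@@H]2OC(C)(C)OC[C@@]12C(C)=O | intermediate
18 | (4aR,8R,8aR)-4a-acetyl-8-[(tert-butyldimethylsilyl)oxy]-2,2,8-trimethylhexahydro-4H-benzo[d][1,3]dioxine-5,7-dione (trans-fused; acetyl anti to H8) | O=C1CC(=O)[C@](C)(O[Si](C)(C)C(C)(C)C)[C@@H]2OC(C)(C)OC[C@@]12C(C)=O | intermediate
19 | (4aS,8R,8aR)-4a-acetyl-8-[(tert-butyldimethylsilyl)oxy]-6-chloro-5-hydroxy-2,2,8-trimethyl-4a,8a-dihydro-4H-benzo[d][1,3]dioxin-7(8H)-one (one enol tautomer shown) | OC1=C(Cl)C(=O)[C@](C)(O[Si](C)(C)C(C)(C)C)[C@@H]2OC(C)(C)OC[C@@]12C(C)=O | intermediate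
20 | sodium enolate of 19 | [Na]OC1=C(Cl)C(=O)[C@](C)(O[Si](C)(C)C(C)(C)C)[C@@H]2OC(C)(C)OC[C@@]12C(C)=O | intermediate
21 | (4aS,8R,8aR)-4a-acetyl-8-[(tert-butyldimethylsilyl)oxy]-6-chloro-2,2,8-trimethyl-7-oxo-4a,7,8,8a-tetrahydro-4H-benzo[d][1,3]dioxin-5-yl trifluoromethanesulfonate | FC(F)(F)S(=O)(=O)OC1=C(Cl)C(=O)[C@](C)(O[Si](C)(C)C(C)(C)C)[C@@H]2OC(C)(C)OC[C@@]12C(C)=O | intermediate
22 | (S)-2-methylbutan-1-ol | CC[C@H](C)CO | starting material
23 | (S)-2-methylbutanal | CC[C@H](C)C=O | intermediate
24 | (2E,4S)-2,4-dimethylhex-2-enal | CC[C@H](C)/C=C(C)/C=O | intermediate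
25 | trimethyl[(3E,5E,7S)-5,7-dimethylnona-3,5-dien-1-yn-1-yl]silane | CC[C@H](C)/C=C(C)/C=C/C#C[Si](C)(C)C | intermediate
26 | (3E,5E,7S)-5,7-dimethylnona-3,5-dien-1-yne | CC[C@H](C)/C=C(C)/C=C/C#C | intermediate
27 | (4aS,8R,8aR)-4a-acetyl-8-[(tert-butyldimethylsilyl)oxy]-6-chloro-5-[(3E,5E,7S)-5,7-dimethylnona-3,5-dien-1-yn-1-yl]-2,2,8-trimethyl-4a,8a-dihydro-4H-benzo[d][1,3]dioxin-7(8H)-one | CC[C@H](C)/C=C(C)/C=C/C#CC1=C(Cl)C(=O)[C@](C)(O[Si](C)(C)C(C)(C)C)[C@@H]2OC(C)(C)OC[C@@]12C(C)=O | intermediate
28 | (4S,5R,6R)-4-acetyl-2-chloro-3-[(3E,5E,7S)-5,7-dimethylnona-3,5-dien-1-yn-1-yl]-5,6-dihydroxy-4-(hydroxymethyl)-6-methylcyclohex-2-en-1-one | CC[C@H](C)/C=C(C)/C=C/C#CC1=C(Cl)C(=O)[C@](C)(O)[C@H](O)[C@]1(CO)C(C)=O | intermediate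
29 | (7R,8R,8aS)-8a-acetyl-5-chloro-3-[(1E,3E,5S)-3,5-dimethylhepta-1,3-dien-1-yl]-7,8-dihydroxy-7-methyl-8,8a-dihydro-1H-isochromen-6(7H)-one | CC[C@H](C)/C=C(C)/C=C/C1=CC2=C(Cl)C(=O)[C@](C)(O)[C@H](O)[C@@]2(C(C)=O)CO1 | target

**Step count and risks**

Total: 21 steps. Longest linear sequence: 15 steps from (S)-lactic acid (steps 1–6, 9–14, 19–21).

Steps most likely to fail:

1. Step 14 – sulfonylation at the wrong enolate oxygen. The two oxygens of the dione enolate differ only in their quaternary neighbours, and counter-ion binding near the C9 acetyl could steer the electrophile to O6 instead of O4a. Fallback from 19, returning at 27, with the polarity of the C4–C4a bond formation reversed. If electrophiles prefer O6, O-methylation (Me2SO4, K2CO3, acetone) gives the C6 methyl enol ether F1. LiN(iPr)2 (1 equiv, THF, −78 °C) then masks the C9 methyl ketone, the only enolizable position, as its lithium enolate. The lithium acetylide of 26 (with CeCl3) adds to the C4a carbonyl to give the tertiary propargylic alcohol F2. Aqueous acid hydrolyses the enol ether with loss of methanol and water (Stork–Danheiser transposition) to give 27.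

2. Step 9 – slow bond formation between a neopentyl aldehyde carbon and a tetrasubstituted enol silane, with retro-aldol cleavage of the congested adduct and erosion of facial selectivity. Fallback from 8 and 9, returning at 13, with the congested bond made in two stages. The same TiCl4-mediated addition with the unsubstituted enol silane 9 gives the C8a–H adduct F3. Me3SiCl/Et3N converts it into the O8-silylated enol silane F4. ZnBr2-catalysed alkylation with benzyl chloromethyl ether then creates the quaternary C8a, and mild acid work-up removes the O8 trimethylsilyl group to give 13.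

3. Step 12 – closure through the axial acetyl group (cis-fused product, wrong C8a) or loss of an acetyl group by attack of the liberated methoxide on the diacetyl carbon. Fallback from 15, returning at 18, with ring B closed at the aldehyde oxidation level, where no alkoxide is set free and the addition is reversible. LiAlH4 (THF, −78 → 0 °C) reduces the ester and both ketones to triol F5. Dess–Martin periodinane re-oxidizes it to keto aldehyde F6. An intramolecular aldol addition of the equatorial acetyl group to the C6 aldehyde (piperidinium acetate, or LiN(SiMe3)2 at −78 °C) forms the same C5–C6 bond and the same ring, giving hydroxy ketone F7. A second Dess–Martin oxidation gives 18.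

**Further compounds**

F1 | step 14 | (4aR,8R,8aR)-4a-acetyl-8-[(tert-butyldimethylsilyl)oxy]-6-chloro-7-methoxy-2,2,8-trimethyl-4a,8a-dihydro-4H-benzo[d][1,3]dioxin-5(8H)-one (C6 methyl enol ether) | O=C1C(Cl)=C(OC)[C@](C)(O[Si](C)(C)C(C)(C)C)[C@@H]2OC(C)(C)OC[C@@]12C(C)=O
F2 | step 14 | C4a propargylic alcohol from acetylide addition to F1 (C4a configuration open, lost on hydrolysis) | CC[C@H](C)/C=C(C)/C=C/C#CC1(O)C(Cl)=C(OC)[C@](C)(O[Si](C)(C)C(C)(C)C)[C@@H]2OC(C)(C)OC[C@@]12C(C)=O
F3 | step 9 | methyl (2R,3R)-4-acetyl-2-[(tert-butyldimethylsilyl)oxy]-3-hydroxy-2-methyl-5-oxohexanoate | COC(=O)[C@](C)(O[Si](C)(C)C(C)(C)C)[C@H](O)C(C(C)=O)C(C)=O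
F4 | step 9 | methyl (2R,3R)-4-acetyl-2-[(tert-butyldimethylsilyl)oxy]-2-methyl-3,5-bis[(trimethylsilyl)oxy]hex-4-enoate | COC(=O)[C@](C)(O[Si](C)(C)C(C)(C)C)[C@H](O[Si](C)(C)C)C(C(C)=O)=C(C)O[Si](C)(C)C
F5 | step 12 | triol from reduction of 15 (C6 primary alcohol, both acetyls as 1-hydroxyethyl, carbinol epimers) | OC[C@](C)(O[Si](C)(C)C(C)(C)C)[C@@H]1OC(C)(C)OCC1(C(C)O)C(C)O
F6 | step 12 | (2R)-2-[(tert-butyldimethylsilyl)oxy]-2-[(4R)-5,5-diacetyl-2,2-dimethyl-1,3-dioxan-4-yl]propanal | O=C[C@](C)(O[Si](C)(C)C(C)(C)C)[C@@H]1OC(C)(C)OCC1(C(C)=O)C(C)=O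
F7 | step 12 | C6 hydroxy analogue of 18 (7-hydroxy-5-ketone in the benzodioxine numbering, C6 epimers) | O=C1CC(O)[C@](C)(O[Si](C)(C)C(C)(C)C)[C@@H]2OC(C)(C)OC[C@@]12C(C)=O
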